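**Strategy.** The synthesis hinges on the enol-ether bond O1–C7a of the dihydrofuran ring (benzofuran numbering). In the key step the C2 hydroxyl of a syn-diol side chain on C3a condenses with C7a, the only enol carbon of a dearomatised acylphloroglucinol ring not engaged in the isobutyryl chelate and flanked by quaternary C7; one acid treatment removes an acetonide and closes the furan by 5-exo cyclodehydration with retention at C2 and defined ring-fusion regiochemistry. The precursor is a monocyclic enolised 2-acylcyclohexane-1,3,5-trione, made by reductive Knoevenagel union of a nerol-derived aldehyde with a core from Fráter–Seebach alkylation and Dieckmann cyclisation; C5 is prenylated last.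

Key step: step 13

Remark: atom labels (O1, C2, C3, C3a, C4–C7, C7a) follow the 2,3-dihydro-1-benzofuran numbering of the target, and C1' is the side-chain carbinol carbon. Enolised triones are written as one tautomer and their descriptors refer to that drawing.

Step 1
Reactants: 1 nerol [(2Z)-3,7-dimethylocta-2,6-dien-1-ol]
Product: 2 [(2R,3S)-3-methyl-3-(4-methylpent-3-en-1-yl)oxiran-2-yl]methanol
Conditions: Ti(OiPr)4 (cat.), D-(−)-diisopropyl tartrate (cat.), t-BuOOH, 4 Å MS, CH2Cl2, −20 °C
Reagents that add atoms: tert-butyl hydroperoxide, CC(C)(C)OO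
Why: Sharpless asymmetric epoxidation, in which the allylic hydroxyl directs oxidation to the 2,3-olefin only and the D-tartrate ligand selects the face that gives the (2R,3S) cis-epoxide.

Step 2
Reactants: 2 [(2R,3S)-3-methyl-3-(4-methylpent-3-en-1-yl)oxiran-2-yl]methanol
Product: 3 (2R,3S)-3,7-dimethyl-1-(phenylsulfanyl)oct-6-ene-2,3-diol
Conditions: PhSH, NaOH (0.5 M aq.), t-BuOH, 75 °C
Reagents that add atoms: thiophenol, Sc1ccccc1
Why: Payne rearrangement with thiolate trapping, in which the C1 alkoxide displaces the epoxide oxygen at C2 with inversion (setting the future C2 of the target and the syn relation to the untouched tertiary C–O) and thiolate opens the terminal epoxide at C1.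

Step 3
Reactants: 3 (2R,3S)-3,7-dimethyl-1-(phenylsulfanyl)oct-6-ene-2,3-diol
Product: 4 (4S,5R)-2,2,4-trimethyl-4-(4-methylpent-3-en-1-yl)-5-[(phenylsulfanyl)methyl]-1,3-dioxolane
Conditions: 2,2-dimethoxypropane, pyridinium p-toluenesulfonate (cat.), CH2Cl2, 23 °C
Reagents that add atoms: 2,2-dimethoxypropane, COC(C)(C)OC
Why: Acid-catalysed ketal exchange protects the only 1,2-diol as its acetonide without touching either stereocentre.

Step 4
Reactants: 4 (4S,5R)-2,2,4-trimethyl-4-(4-methylpent-3-en-1-yl)-5-[(phenylsulfanyl)methyl]-1,3-dioxolane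
Product: 5 (4S,5R)-2,2,4-trimethyl-4-(4-methylpent-3-en-1-yl)-5-[(phenylsulfinyl)methyl]-1,3-dioxolane (both sulfur epimers)
Conditions: NaIO4, MeOH/H2O, 0 to 23 °C
Reagents that add atoms: sodium periodate, [Na+].[O-]I(=O)(=O)=O
Why: Periodate oxidises the sulfide chemoselectively to the sulfoxide and leaves the trisubstituted olefin alone.

Step 5
Reactants: 5 (4S,5R)-2,2,4-trimethyl-4-(4-methylpent-3-en-1-yl)-5-[(phenylsulfinyl)methyl]-1,3-dioxolane
Product: 7 (4R,5S)-2,2,5-trimethyl-5-(4-methylpent-3-en-1-yl)-1,3-dioxolane-4-carbaldehyde, via trifluoroacetoxy sulfide 6 (not isolated)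
Conditions: (CF3CO)2O, 2,6-lutidine, MeCN, 0 °C; then aq. NaHCO3, 23 °C
Reagents that add atoms: trifluoroacetic anhydride, O=C(OC(=O)C(F)(F)F)C(F)(F)F
Why: Pummerer rearrangement of the only α-CH2 followed by mild hydrolysis of the O,S-acetal ester should release the aldehyde, the buffered conditions being chosen so that the α-alkoxy stereocentre is not epimerised.

Step 6
Reactants: 8 methyl (3S)-3-hydroxybutanoate
Product: 9 methyl (2S,3S)-3-hydroxy-2-(3-methylbut-2-en-1-yl)butanoate
Conditions: lithium diisopropylamide (2.2 equiv), THF, −50 to −20 °C; prenyl bromide, DMPU, −20 to 0 °C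
Reagents that add atoms: 1-bromo-3-methylbut-2-ene, CC(C)=CCBr
Why: Fráter–Seebach alkylation, in which the lithium-chelated alkoxide enolate is alkylated on the face anti to the C3 methyl group to give the anti (2S,3S) product.

Step 7
Reactants: 9 methyl (2S,3S)-3-hydroxy-2-(3-methylbut-2-en-1-yl)butanoate
Product: 10 methyl (2R)-2-[(1S)-1-hydroxyethyl]-2,5-dimethylhex-4-enoate
Conditions: lithium diisopropylamide (2.2 equiv), THF/DMPU, −50 to −10 °C; MeI
Reagents that add atoms: iodomethane, CI
Why: Second Fráter–Seebach alkylation, in which methyl enters the same chelate-defined face so that the order prenyl then methyl fixes the quaternary centre as (2R), the future C7.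

Step 8
Reactants: 10 methyl (2R)-2-[(1S)-1-hydroxyethyl]-2,5-dimethylhex-4-enoate
Product: 11 methyl (2R)-2-acetyl-2,5-dimethylhex-4-enoate
Conditions: Dess–Martin periodinane, NaHCO3, CH2Cl2, 23 °C
Reagents that add atoms: none
Why: Dess–Martin oxidation of the secondary alcohol gives the β-keto ester, whose quaternary α-carbon cannot epimerise.

Step 9
Reactants: 11 methyl (2R)-2-acetyl-2,5-dimethylhex-4-enoate
Product: 12 methyl (2R)-2,6-dimethyl-2-(3-methylbut-2-en-1-yl)-3,5-dioxoheptanoate
Conditions: LiN(SiMe3)2 (2.1 equiv), THF, −78 °C; i-PrCOCl, −78 to 0 °C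
Reagents that add atoms: 2-methylpropanoyl chloride, CC(C)C(Cl)=O
Why: Claisen-type C-acylation of the lithium enolate at the only enolisable position (the acetyl methyl, future C5), the second equivalent of base trapping the more acidic β-diketone.

Step 10
Reactants: 12 methyl (2R)-2,6-dimethyl-2-(3-methylbut-2-en-1-yl)-3,5-dioxoheptanoate
Product: 13 methyl (2R)-4-acetyl-2,6-dimethyl-2-(3-methylbut-2-en-1-yl)-3,5-dioxoheptanoate
Conditions: MgCl2, pyridine, AcCl, CH2Cl2, 0 to 23 °C
Reagents that add atoms: acetyl chloride, CC(Cl)=O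
Why: Magnesium-chelate (soft-enolisation) C-acylation of the β-diketone at its central carbon gives the triacylmethane that carries both the future exocyclic isobutyryl group and the two-carbon unit C4–C3a.

Step 11
Reactants: 13 methyl (2R)-4-acetyl-2,6-dimethyl-2-(3-methylbut-2-en-1-yl)-3,5-dioxoheptanoate
Product: 14 (4S)-3,5-dihydroxy-4-methyl-4-(3-methylbut-2-en-1-yl)-2-(2-methylpropanoyl)cyclohexa-2,5-dien-1-one
Conditions: lithium diisopropylamide (3.2 equiv), THF, −78 to 23 °C; then aq. HCl
Reagents that add atoms: none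
Why: Intramolecular Claisen (Dieckmann-type) condensation, in which the dianion's acetyl carbanion attacks the methyl ester 6-exo-trig to form the carbocycle (ester carbon becomes C7a, acetyl carbons become C4 and C3a); the quaternary carbon is not touched and becomes the ring stereocentre C7.

Step 12
Reactants: 14 (4S)-3,5-dihydroxy-4-methyl-4-(3-methylbut-2-en-1-yl)-2-(2-methylpropanoyl)cyclohexa-2,5-dien-1-one, 7 (4R,5S)-2,2,5-trimethyl-5-(4-methylpent-3-en-1-yl)-1,3-dioxolane-4-carbaldehyde
Product: 16 (4S)-3,5-dihydroxy-4-methyl-4-(3-methylbut-2-en-1-yl)-2-(2-methylpropanoyl)-6-{[(4S,5S)-2,2,5-trimethyl-5-(4-methylpent-3-en-1-yl)-1,3-dioxolan-4-yl]methyl}cyclohexa-2,5-dien-1-one, via alkylidene trione 15 (not isolated)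
Conditions: L-proline (0.2 equiv), Hantzsch ester (diethyl 2,6-dimethyl-1,4-dihydropyridine-3,5-dicarboxylate, 1.1 equiv), CH2Cl2, 23 °C
Reagents that add atoms: none
Why: Organocatalytic three-component reductive alkylation (Knoevenagel condensation at the only C–H ring carbon, C3a, then conjugate hydride transfer from the Hantzsch ester); no stereocentre is formed, and the α-alkoxy centre of the aldehyde should survive because the iminium is captured faster than it can form an enamine.

Step 13
Reactants: 16 (4S)-3,5-dihydroxy-4-methyl-4-(3-methylbut-2-en-1-yl)-2-(2-methylpropanoyl)-6-{[(4S,5S)-2,2,5-trimethyl-5-(4-methylpent-3-en-1-yl)-1,3-dioxolan-4-yl]methyl}cyclohexa-2,5-dien-1-one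
Product: 18 (2S,7R)-6-hydroxy-2-[(2S)-2-hydroxy-6-methylhept-5-en-2-yl]-7-methyl-7-(3-methylbut-2-en-1-yl)-5-(2-methylpropanoyl)-2,3-dihydro-1-benzofuran-4(7H)-one, via diol 17 (not isolated)
Conditions: p-TsOH·H2O (0.1 equiv), MeOH, 23 °C; then toluene, 4 Å MS, 50 °C
Reagents that add atoms: none
Why: Acid cleaves the acetonide to diol 17, whose secondary C2 hydroxyl adds to the protonated keto tautomer at C7a of the vinylogous acid O=C4–C3a=C7a–OH and water is then lost, an intramolecular Fischer-type vinylogous esterification whose closest known relative is the acid-catalysed conversion of cyclic 1,3-diones and alcohols into 3-alkoxy-enones. The dihydrofuran ring (O1, C2, C3, C3a, C7a) is closed by formation of the O1–C7a bond in the 5-exo-trig mode. No stereocentre is created: the C2–O bond is never broken, so the configuration set by the Payne inversion is retained, and C1' and C7 are untouched (the C7 descriptor changes only because of the enol tautomer). Closure at C7a rather than C4 is secured because the C4/C5/C6 acyl-triketone unit is locked as a hydrogen-bonded enol chelate with the isobutyryl group, whereas the C7a enol is free and its etherification preserves that chelate. The secondary hydroxyl should win over the tertiary one because it is less hindered and closes a five- rather than a six-membered ring, and the mild acid is chosen to avoid ionisation of the tertiary alcohol and addition of enols to the prenyl olefins.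

Step 14
Reactants: 18 (2S,7R)-6-hydroxy-2-[(2S)-2-hydroxy-6-methylhept-5-en-2-yl]-7-methyl-7-(3-methylbut-2-en-1-yl)-5-(2-methylpropanoyl)-2,3-dihydro-1-benzofuran-4(7H)-one
Product: 19 (2S,5R,7S)-2-[(2S)-2-hydroxy-6-methylhept-5-en-2-yl]-7-methyl-5,7-bis(3-methylbut-2-en-1-yl)-5-(2-methylpropanoyl)-2,3-dihydro-1-benzofuran-4,6(5H,7H)-dione
Conditions: Pd(PPh3)4 (0.05 equiv), prenyl acetate, Et3N, THF, 45 °C
Reagents that add atoms: 3-methylbut-2-en-1-yl acetate, CC(=O)OCC=C(C)C
Why: Tsuji–Trost allylic alkylation, in which zerovalent palladium ionises prenyl acetate and the soft triketonate attacks the unsubstituted terminus of the π-prenyl complex through C5 (O-allyl products re-ionise); the new quaternary centre should form by approach anti to the bulkier C7 prenyl arm, on the face of the C7 methyl group, which places the two prenyl groups trans (5R).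

**Compound list**

1 | nerol, (2Z)-3,7-dimethylocta-2,6-dien-1-ol | CC(C)=CCC/C(C)=C\CO | starting material
2 | [(2R,3S)-3-methyl-3-(4-methylpent-3-en-1-yl)oxiran-2-yl]methanol | OC[C@H]1O[C@@]1(C)CCC=C(C)C | intermediate
3 | (2R,3S)-3,7-dimethyl-1-(phenylsulfanyl)oct-6-ene-2,3-diol | CC(C)=CCC[C@](C)(O)[C@@H](O)CSc1ccccc1 | intermediate
4 | (4S,5R)-2,2,4-trimethyl-4-(4-methylpent-3-en-1-yl)-5-[(phenylsulfanyl)methyl]-1,3-dioxolane | CC(C)=CCC[C@]1(C)OC(C)(C)O[C@H]1CSc1ccccc1 | intermediate
5 | (4S,5R)-2,2,4-trimethyl-4-(4-methylpent-3-en-1-yl)-5-[(phenylsulfinyl)methyl]-1,3-dioxolane (both sulfur epimers) | CC(C)=CCC[C@]1(C)OC(C)(C)O[C@H]1CS(=O)c1ccccc1 | intermediate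
6 | (phenylsulfanyl)[(4R,5S)-2,2,5-trimethyl-5-(4-methylpent-3-en-1-yl)-1,3-dioxolan-4-yl]methyl trifluoroacetate (both epimers at the O,S-acetal carbon) | CC(C)=CCC[C@]1(C)OC(C)(C)O[C@H]1C(OC(=O)C(F)(F)F)Sc1ccccc1 | intermediate
7 | (4R,5S)-2,2,5-trimethyl-5-(4-methylpent-3-en-1-yl)-1,3-dioxolane-4-carbaldehyde | CC(C)=CCC[C@]1(C)OC(C)(C)O[C@H]1C=O | intermediate
8 | methyl (3S)-3-hydroxybutanoate | C[C@H](O)CC(=O)OC | starting material
9 | methyl (2S,3S)-3-hydroxy-2-(3-methylbut-2-en-1-yl)butanoate | C[C@H](O)[C@H](CC=C(C)C)C(=O)OC | intermediate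
10 | methyl (2R)-2-[(1S)-1-hydroxyethyl]-2,5-dimethylhex-4-enoate | C[C@H](O)[C@@](C)(CC=C(C)C)C(=O)OC | intermediate
11 | methyl (2R)-2-acetyl-2,5-dimethylhex-4-enoate | CC(=O)[C@@](C)(CC=C(C)C)C(=O)OC | intermediate
12 | methyl (2R)-2,6-dimethyl-2-(3-methylbut-2-en-1-yl)-3,5-dioxoheptanoate | CC(C)C(=O)CC(=O)[C@@](C)(CC=C(C)C)C(=O)OC | intermediate
13 | methyl (2R)-4-acetyl-2,6-dimethyl-2-(3-methylbut-2-en-1-yl)-3,5-dioxoheptanoate (C4 enolised, not a stereocentre) | CC(C)C(=O)C(C(C)=O)C(=O)[C@@](C)(CC=C(C)C)C(=O)OC | intermediate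
14 | (4S)-3,5-dihydroxy-4-methyl-4-(3-methylbut-2-en-1-yl)-2-(2-methylpropanoyl)cyclohexa-2,5-dien-1-one | CC(C)C(=O)C1=C(O)[C@@](C)(CC=C(C)C)C(O)=CC1=O | intermediate
15 | (4R)-3-hydroxy-4-methyl-4-(3-methylbut-2-en-1-yl)-2-(2-methylpropanoyl)-6-{[(4S,5S)-2,2,5-trimethyl-5-(4-methylpent-3-en-1-yl)-1,3-dioxolan-4-yl]methylidene}cyclohex-2-ene-1,5-dione (Knoevenagel adduct; ring centre spatially as in 14; alkene geometry undefined) | CC(C)C(=O)C1=C(O)[C@@](C)(CC=C(C)C)C(=O)C(=C[C@@H]2OC(C)(C)O[C@@]2(C)CCC=C(C)C)C1=O | intermediate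
16 | (4S)-3,5-dihydroxy-4-methyl-4-(3-methylbut-2-en-1-yl)-2-(2-methylpropanoyl)-6-{[(4S,5S)-2,2,5-trimethyl-5-(4-methylpent-3-en-1-yl)-1,3-dioxolan-4-yl]methyl}cyclohexa-2,5-dien-1-one | CC(C)C(=O)C1=C(O)[C@@](C)(CC=C(C)C)C(O)=C(C[C@@H]2OC(C)(C)O[C@@]2(C)CCC=C(C)C)C1=O | intermediate
17 | (4S)-6-[(2S,3S)-2,3-dihydroxy-3,7-dimethyloct-6-en-1-yl]-3,5-dihydroxy-4-methyl-4-(3-methylbut-2-en-1-yl)-2-(2-methylpropanoyl)cyclohexa-2,5-dien-1-one | CC(C)C(=O)C1=C(O)[C@@](C)(CC=C(C)C)C(O)=C(C[C@H](O)[C@@](C)(O)CCC=C(C)C)C1=O | intermediate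
18 | (2S,7R)-6-hydroxy-2-[(2S)-2-hydroxy-6-methylhept-5-en-2-yl]-7-methyl-7-(3-methylbut-2-en-1-yl)-5-(2-methylpropanoyl)-2,3-dihydro-1-benzofuran-4(7H)-one (C7 spatially as in the target) | CC(C)=CCC[C@](C)(O)[C@@H]1CC2=C(O1)[C@](C)(CC=C(C)C)C(O)=C(C(=O)C(C)C)C2=O | intermediate
19 | (2S,5R,7S)-2-[(2S)-2-hydroxy-6-methylhept-5-en-2-yl]-7-methyl-5,7-bis(3-methylbut-2-en-1-yl)-5-(2-methylpropanoyl)-2,3-dihydro-1-benzofuran-4,6(5H,7H)-dione | CC(C)=CCC[C@](C)(O)[C@@H]1CC2=C(O1)[C@](C)(CC=C(C)C)C(=O)[C@](CC=C(C)C)(C(=O)C(C)C)C2=O | target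

**Step count.** Total: 14 steps. Longest linear sequence: 9 steps (steps 6 to 14, from methyl (3S)-3-hydroxybutanoate); the aldehyde branch (steps 1 to 5) joins at step 12.

**Steps most likely to fail**

Step 14. The methyl and prenyl groups on C7 differ little in size, so facial discrimination in the C5 alkylation may be poor, and O-allylation may persist. The fallback sets out from 18 and replaces substrate control by ligand control. Allylation with allyl acetate, Pd2(dba)3 and the trans-N,N'-bis[2-(diphenylphosphino)benzoyl]cyclohexane-1,2-diamine enantiomer that delivers 5R (Et3N, CH2Cl2) would give (2S,5R,7S)-2-[(2S)-2-hydroxy-6-methylhept-5-en-2-yl]-7-methyl-7-(3-methylbut-2-en-1-yl)-5-(2-methylpropanoyl)-5-(prop-2-en-1-yl)-2,3-dihydro-1-benzofuran-4,6(5H,7H)-dione F1. The sense of induction of this ligand is to be established on the first run. Cross-metathesis of the terminal olefin of F1 with 2-methyl-2-butene (second-generation Grubbs catalyst, 40 °C) then comes back to 19.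

Step 13. The alcohol may close onto C4 instead of C7a, the tertiary hydroxyl may compete to give the six-membered ether, or the acid may add an enol to a prenyl olefin. The fallback sets out from 2 and 14 and closes the same ring through its other C–O bond. Oxidation of 2 (SO3·pyridine, DMSO, Et3N) gives (2S,3S)-3-methyl-3-(4-methylpent-3-en-1-yl)oxirane-2-carbaldehyde F2. Union with 14 under the conditions of step 12 gives (4S)-3,5-dihydroxy-4-methyl-4-(3-methylbut-2-en-1-yl)-6-{[(2R,3S)-3-methyl-3-(4-methylpent-3-en-1-yl)oxiran-2-yl]methyl}-2-(2-methylpropanoyl)cyclohexa-2,5-dien-1-one F3. Its free C7a enol oxygen opens the epoxide at C2 (5-exo-tet, inversion; Et3N, CH2Cl2, 23 °C) and the route is rejoined at 18, with the same configuration because C2 of 2 is inverted once in either route.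

Step 11. The second deprotonation of the triketonate may be incomplete, or retro-Claisen loss of an acyl group or O-acylation may take over. The fallback sets out from 12. C-acylation with methyl 3-chloro-3-oxopropanoate (MgCl2, pyridine) gives methyl (2R)-4-(3-methoxy-3-oxopropanoyl)-2,6-dimethyl-2-(3-methylbut-2-en-1-yl)-3,5-dioxoheptanoate F4. Its doubly activated methylene closes the ring under mild base (DBU, THF) to methyl (3R)-2,4-dihydroxy-3-methyl-3-(3-methylbut-2-en-1-yl)-5-(2-methylpropanoyl)-6-oxocyclohexa-1,4-diene-1-carboxylate F5. Saponification and decarboxylation (aq. NaOH, then HCl, 50 °C) come back to 14.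

**Further compounds**

F1 | step 14 | (2S,5R,7S)-2-[(2S)-2-hydroxy-6-methylhept-5-en-2-yl]-7-methyl-7-(3-methylbut-2-en-1-yl)-5-(2-methylpropanoyl)-5-(prop-2-en-1-yl)-2,3-dihydro-1-benzofuran-4,6(5H,7H)-dione | CC(C)=CCC[C@](C)(O)[C@@H]1CC2=C(O1)[C@](C)(CC=C(C)C)C(=O)[C@](CC=C)(C(=O)C(C)C)C2=O
F2 | step 13 | (2S,3S)-3-methyl-3-(4-methylpent-3-en-1-yl)oxirane-2-carbaldehyde | O=C[C@H]1O[C@@]1(C)CCC=C(C)C
F3 | step 13 | (4S)-3,5-dihydroxy-4-methyl-4-(3-methylbut-2-en-1-yl)-6-{[(2R,3S)-3-methyl-3-(4-methylpent-3-en-1-yl)oxiran-2-yl]methyl}-2-(2-methylpropanoyl)cyclohexa-2,5-dien-1-one | CC(C)C(=O)C1=C(O)[C@@](C)(CC=C(C)C)C(O)=C(C[C@H]2O[C@@]2(C)CCC=C(C)C)C1=O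
F4 | step 11 | methyl (2R)-4-(3-methoxy-3-oxopropanoyl)-2,6-dimethyl-2-(3-methylbut-2-en-1-yl)-3,5-dioxoheptanoate | CC(C)C(=O)C(C(=O)CC(=O)OC)C(=O)[C@@](C)(CC=C(C)C)C(=O)OC
F5 | step 11 | methyl (3R)-2,4-dihydroxy-3-methyl-3-(3-methylbut-2-en-1-yl)-5-(2-methylpropanoyl)-6-oxocyclohexa-1,4-diene-1-carboxylate | CC(C)C(=O)C1=C(O)[C@@](C)(CC=C(C)C)C(O)=C(C(=O)OC)C1=O
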